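**Plan**

Numbering: ring carbon C1 carries CH2OBz, C3 the benzoate, C4–C6 the three hydroxyls. Retrosynthesis: both benzoates come off (C–O), the cis-4,5-diol is read as a masked cis-alkene, and the resulting cyclohexa-1,4-diene is cut at C1=C2 and at C4–C5 (as C4=C5) into two penta-1,4-dien-3-ol units (C1/C6/C5 and C2/C3/C4).
Enabling feature: O3 and O6 are cis-1,4 across the six-membered ring, each on the carbon lying between the two bonds to be made, so one iPr2Si atom can join the two dienols through O3 and O6. One double ring-closing metathesis then gives a 2,4-dioxa-3-silabicyclo[3.2.2]nona-6,8-diene (two seven-membered silaketal rings sharing the carbocycle).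
Forward order: vinylalumination builds the ester dienol, kinetic resolution, silyl ketal union with penta-1,4-dien-3-ol, double RCM (ring formed), OsO4 on C4=C5, ester to CH2OH, silicon off, two site-selective benzoylations.
Stereochemistry: C6 from a Sharpless kinetic resolution; C3 from the tether, since only the isomer with O3 cis to O6 can be bridged (the prochiral divinyl carbinol is funnelled into one configuration); C4 and C5 from dihydroxylation on the face away from the O–Si–O bridge.

Key step: step 4

**Route**

Step 1
Reactants: 1 methyl propiolate; 2 acrolein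
Product: 4 methyl (±)-3-hydroxy-2-methylidenepent-4-enoate, via vinylalane 3 (not isolated)
Conditions: iBu2AlH, NMO, THF, 0 °C; then 2, 0 °C to rt; aq. KNaC4H4O6 (potassium sodium tartrate)
Reagents that add atoms: none
Why: Hydroalumination of the ynoate by the iBu2AlH–NMO complex places aluminium on the α-carbon and this vinylalane adds 1,2 to the aldehyde of acrolein (vinylalumination, a route to Morita–Baylis–Hillman-type adducts that avoids the amine catalysts which polymerise acrolein); the carbinol centre is formed racemic here.

Step 2
Reactants: 4 methyl (±)-3-hydroxy-2-methylidenepent-4-enoate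
Product: 5 methyl (3R)-3-hydroxy-2-methylidenepent-4-enoate
Conditions: Ti(OiPr)4 (0.2 equiv), D-(−)-diisopropyl tartrate (0.26 equiv), t-BuOOH (0.6 equiv), 4 Å MS, CH2Cl2, −20 °C, run to a little over half conversion
Reagents that add atoms: none
Why: Sharpless kinetic resolution: with D-(−)-diisopropyl tartrate the titanium tartrate catalyst should epoxidise the vinyl group of the (3S)-alcohol much faster than that of the (3R)-alcohol, the electron-poor acrylate alkene is inert to this electrophilic oxidant, and the unreacted (3R)-enantiomer, which carries the future C6 configuration, is recovered.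

Step 3
Reactants: 5 methyl (3R)-3-hydroxy-2-methylidenepent-4-enoate; 6 penta-1,4-dien-3-ol
Product: 8 methyl (3R)-2-methylidene-3-({[(penta-1,4-dien-3-yl)oxy]di(propan-2-yl)silyl}oxy)pent-4-enoate, via chlorosilyl ether 7 (not isolated)
Conditions: iPr2SiCl2 (1.05 equiv), imidazole, CH2Cl2, 0 °C; then 6 (1.3 equiv), imidazole, DMAP (cat.), rt
Reagents that add atoms: dichlorodi(propan-2-yl)silane, CC(C)[Si](Cl)(Cl)C(C)C
Why: Stepwise silyl ether formation: the first chloride of the hindered dichlorosilane is displaced by the secondary alcohol at 0 °C and the second only after the second alcohol and DMAP are added, so the mixed silyl ketal should form in preference to the symmetrical ones, and no stereocentre is touched.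

Step 4
Reactants: 8 methyl (3R)-2-methylidene-3-({[(penta-1,4-dien-3-yl)oxy]di(propan-2-yl)silyl}oxy)pent-4-enoate
Product: 9 methyl (1S,5R)-3,3-di(propan-2-yl)-2,4-dioxa-3-silabicyclo[3.2.2]nona-6,8-diene-6-carboxylate
Conditions: second-generation Hoveyda–Grubbs catalyst RuCl2(H2IMes)(=CH-C6H4-2-OiPr) (10 mol%), 1,4-benzoquinone (20 mol%), toluene (0.003 M), 80 °C, slow Ar purge towards the end
Reagents that add atoms: none
Why: Two ring-closing olefin metatheses run in sequence by the metallacyclobutane mechanism (a ruthenium alkylidene loads on a monosubstituted vinyl group, [2+2] to a ruthenacyclobutane, cycloreversion with loss of ethylene), the closest known reaction types being temporary-silicon-tethered RCM of two allylic alcohols and RCM of acrylates to cyclic enoates. The first event joins the vinyl group of the ester fragment to one vinyl group of the divinyl carbinol and closes a seven-membered 1,3-dioxa-2-silacyclohept-5-ene, which creates the future C4–C5 bond as a necessarily Z alkene. The second event joins the remaining vinyl group to the acrylate methylidene across that ring and closes the six-membered carbocycle together with the second seven-membered silaketal ring, which creates the C1=C2 bond and the bicyclo[3.2.2] frame. The one new stereocentre, C3 of the target, is set by the tether: the two vinyl groups of the divinyl carbinol are diastereotopic, and only the monocycle whose leftover vinyl group is cis to the acrylate unit on C6 can be bridged, so the configuration of C6 dictates that of C3. The first closure should favour this cis isomer (both substituents pseudo-equatorial) and, as the closure of a nearly strain-free ring, should be reversible under the ethylene set free, so trans material can re-open while the irreversible second loss of ethylene drains the mixture into the bridged diene. The selectivities needed are ring closure over oligomerisation (high dilution and the Thorpe–Ingold effect of the iPr2Si group), reaction of the electron-poor 1,1-disubstituted alkene last and intramolecularly (the carbene forms on a vinyl group and pairing within one fragment would need a three-membered ring), and no migration of the bis-allylic C–H bonds (benzoquinone traps ruthenium hydrides).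

Step 5
Reactants: 9 methyl (1S,5R)-3,3-di(propan-2-yl)-2,4-dioxa-3-silabicyclo[3.2.2]nona-6,8-diene-6-carboxylate
Product: 10 methyl (1R,5S,8R,9S)-8,9-dihydroxy-3,3-di(propan-2-yl)-2,4-dioxa-3-silabicyclo[3.2.2]non-6-ene-6-carboxylate
Conditions: OsO4 (5 mol%), NMO (1.5 equiv), acetone/H2O 9:1, rt; aq. Na2SO3
Reagents that add atoms: osmium tetroxide, O=[Os](=O)(=O)=O; N-methylmorpholine N-oxide, C[N+]1([O-])CCOCC1; water, O
Why: Upjohn dihydroxylation: the electrophilic OsO4 adds suprafacially to the electron-rich cis-disubstituted C8=C9 bridge and should leave the conjugated ester alkene alone, and it should approach from the face remote from the O–Si(iPr)2–O bridge, anti to both allylic C–O bonds, which places the new cis-diol trans to the oxygens on C1 and C5.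

Step 6
Reactants: 10 methyl (1R,5S,8R,9S)-8,9-dihydroxy-3,3-di(propan-2-yl)-2,4-dioxa-3-silabicyclo[3.2.2]non-6-ene-6-carboxylate
Product: 11 (1R,5S,8R,9S)-6-(hydroxymethyl)-3,3-di(propan-2-yl)-2,4-dioxa-3-silabicyclo[3.2.2]non-6-ene-8,9-diol
Conditions: iBu2AlH (5 equiv), CH2Cl2, −78 to −40 °C; aq. KNaC4H4O6
Reagents that add atoms: none
Why: iBu2AlH reduces the α,β-unsaturated ester 1,2 to the allylic alcohol at low temperature (the free diol only consumes extra hydride), and the silyl ketal and all stereocentres are untouched.

Step 7
Reactants: 11 (1R,5S,8R,9S)-6-(hydroxymethyl)-3,3-di(propan-2-yl)-2,4-dioxa-3-silabicyclo[3.2.2]non-6-ene-8,9-diol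
Product: 12 (1R,2S,3R,4S)-5-(hydroxymethyl)cyclohex-5-ene-1,2,3,4-tetrol
Conditions: HF·pyridine, THF/pyridine, 0 °C to rt; quench Me3SiOMe, evaporate
Reagents that add atoms: none
Why: Fluoride cleaves both Si–O bonds of the silyl ketal (desilylation) under buffered conditions that should not ionise the allylic alcohols, and every by-product is volatile, which suits the water-soluble pentol.

Step 8
Reactants: 12 (1R,2S,3R,4S)-5-(hydroxymethyl)cyclohex-5-ene-1,2,3,4-tetrol
Product: 15 (1R,4S,5R,6R)-4,5,6-trihydroxy-3-(hydroxymethyl)cyclohex-2-en-1-yl benzoate, via bis(phenylboronate) 13 (not isolated), via benzoylated bis(phenylboronate) 14 (not isolated)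
Conditions: PhB(OH)2 (2.1 equiv), pyridine, 4 Å MS, rt; BzCl (1.2 equiv), 0 °C to rt; then pinacol (5 equiv), MeOH, rt
Reagents that add atoms: benzoyl chloride, O=C(Cl)c1ccccc1
Why: Transient boronate protection as used for sugars: phenylboronic acid ties up the only cis-1,2-diol (O2/O3, five-membered ester) and the only 1,3-diol (O4 and the hydroxymethyl oxygen O7, six-membered ester) while the trans-1,2 pairs cannot bridge, so the allylic C1 hydroxyl is the one free site for acylation by benzoyl chloride, and pinacol then strips both boronates by transesterification.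

Step 9
Reactants: 15 (1R,4S,5R,6R)-4,5,6-trihydroxy-3-(hydroxymethyl)cyclohex-2-en-1-yl benzoate
Product: 16 [(3R,4R,5R,6S)-3-(benzoyloxy)-4,5,6-trihydroxycyclohex-1-en-1-yl]methyl benzoate
Conditions: BzCl (1.05 equiv), 2,4,6-collidine, CH2Cl2/THF, −40 °C
Reagents that add atoms: benzoyl chloride, O=C(Cl)c1ccccc1
Why: Site-selective acylation: at −40 °C with the weak hindered base collidine, benzoyl chloride should esterify the primary allylic hydroxyl far faster than the three secondary ones, and the low temperature and absence of strong base guard against benzoyl migration.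

**Compound list**

1 | methyl propiolate | C#CC(=O)OC | starting material
2 | acrolein | C=CC=O | starting material
3 | methyl 2-[bis(2-methylpropyl)alumanyl]prop-2-enoate | C=C(C(=O)OC)[Al](CC(C)C)CC(C)C | intermediate (not isolated)
4 | methyl (±)-3-hydroxy-2-methylidenepent-4-enoate | C=CC(O)C(=C)C(=O)OC | intermediate
5 | methyl (3R)-3-hydroxy-2-methylidenepent-4-enoate | C=C[C@@H](O)C(=C)C(=O)OC | intermediate
6 | penta-1,4-dien-3-ol | C=CC(O)C=C | starting material
7 | methyl (3R)-3-{[chlorodi(propan-2-yl)silyl]oxy}-2-methylidenepent-4-enoate | C=C[C@@H](O[Si](Cl)(C(C)C)C(C)C)C(=C)C(=O)OC | intermediate (not isolated)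
8 | methyl (3R)-2-methylidene-3-({[(penta-1,4-dien-3-yl)oxy]di(propan-2-yl)silyl}oxy)pent-4-enoate | C=C[C@@H](O[Si](OC(C=C)C=C)(C(C)C)C(C)C)C(=C)C(=O)OC | intermediate
9 | methyl (1S,5R)-3,3-di(propan-2-yl)-2,4-dioxa-3-silabicyclo[3.2.2]nona-6,8-diene-6-carboxylate | COC(=O)C1=C[C@@H]2C=C[C@H]1O[Si](C(C)C)(C(C)C)O2 | intermediate
10 | methyl (1R,5S,8R,9S)-8,9-dihydroxy-3,3-di(propan-2-yl)-2,4-dioxa-3-silabicyclo[3.2.2]non-6-ene-6-carboxylate (diol anti to the O–Si–O bridge) | COC(=O)C1=C[C@@H]2[C@H](O)[C@H](O)[C@H]1O[Si](C(C)C)(C(C)C)O2 | intermediate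
11 | (1R,5S,8R,9S)-6-(hydroxymethyl)-3,3-di(propan-2-yl)-2,4-dioxa-3-silabicyclo[3.2.2]non-6-ene-8,9-diol | OCC1=C[C@@H]2[C@H](O)[C@H](O)[C@H]1O[Si](C(C)C)(C(C)C)O2 | intermediate
12 | (1R,2S,3R,4S)-5-(hydroxymethyl)cyclohex-5-ene-1,2,3,4-tetrol | OCC1=C[C@@H](O)[C@H](O)[C@H](O)[C@H]1O | intermediate
13 | 2,3:4,7-bis-O-(phenylboranediyl) derivative of 12 (C1 hydroxyl free) | B1(c2ccccc2)OCC2=C[C@@H](O)[C@@H]3OB(c4ccccc4)O[C@@H]3[C@H]2O1 | intermediate (not isolated)
14 | 1-O-benzoyl-2,3:4,7-bis-O-(phenylboranediyl) derivative of 12 | B1(c2ccccc2)OCC2=C[C@@H](OC(=O)c5ccccc5)[C@@H]3OB(c4ccccc4)O[C@@H]3[C@H]2O1 | intermediate (not isolated)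
15 | (1R,4S,5R,6R)-4,5,6-trihydroxy-3-(hydroxymethyl)cyclohex-2-en-1-yl benzoate | OCC1=C[C@@H](OC(=O)c2ccccc2)[C@H](O)[C@H](O)[C@H]1O | intermediate
16 | [(3R,4R,5R,6S)-3-(benzoyloxy)-4,5,6-trihydroxycyclohex-1-en-1-yl]methyl benzoate | O=C(OCC1=C[C@@H](OC(=O)c2ccccc2)[C@H](O)[C@H](O)[C@H]1O)c1ccccc1 | target

**Summary**

Total step count: 9. Longest linear sequence: 9 steps (from methyl propiolate and acrolein; penta-1,4-dien-3-ol enters as bought).

Steps most likely to fail:

1. Step 4. The second, bridging ring closure may lose out to oligomerisation, or the first closure may use the wrong diastereotopic vinyl group and fail to re-open. The fallback sets out from 8 and comes back at 12, with the second ring closed without the bridge. The first-generation Grubbs catalyst RuCl2(PCy3)2(=CHPh) in CH2Cl2 should join only the two monosubstituted vinyl groups and give, after separation from its trans isomer, the cis seven-membered silaketal methyl 2-[(4R,7R)-7-ethenyl-2,2-di(propan-2-yl)-4,7-dihydro-1,3,2-dioxasilepin-4-yl]prop-2-enoate F1. HF·pyridine removes silicon to give methyl (3R,4Z,6R)-3,6-dihydroxy-2-methylideneocta-4,7-dienoate F2. RCM of this Z-triene with the second-generation Hoveyda–Grubbs catalyst gives methyl (3S,6R)-3,6-dihydroxycyclohexa-1,4-diene-1-carboxylate F3, kept free of acid and base to avoid aromatisation. OsO4/NMO anti to both allylic hydroxyls gives methyl (3R,4S,5R,6S)-3,4,5,6-tetrahydroxycyclohex-1-ene-1-carboxylate F4, and excess iBu2AlH in THF reduces this to 12.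

2. Step 8. Boronate formation may be incomplete or may scramble, so that benzoylation is not confined to the C1 hydroxyl. The fallback sets out from 12 and comes back at 15, with isolated acetals in place of transient boronates. 2,2-Dimethoxypropane and CSA in DMF give the 2,3:4,7-di-O-isopropylidene derivative of 12 F5, with only the C1 hydroxyl free. BzCl, pyridine and DMAP give its 1-O-benzoate F6, and 80% aqueous AcOH at 40 °C removes both acetonides to give 15.

3. Step 2. The epoxidation of the vinyl group next to the electron-poor acrylate may be too slow or too poorly enantiomer-selective for a clean resolution. The fallback sets out from 4 and comes back at 5, with an enzymatic resolution. Burkholderia cepacia lipase (Amano PS) with vinyl acetate in t-BuOMe should, by the usual size rule for lipases (acrylate unit large, vinyl medium), acylate the (3R)-alcohol to methyl (3R)-3-(acetyloxy)-2-methylidenepent-4-enoate F7, which is separated from the unreacted (3S)-alcohol. Methanolysis catalysed by CAL-B, which avoids the SN2' chemistry that base would trigger, returns 5.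

Further compounds
F1 | step 4 | methyl 2-[(4R,7R)-7-ethenyl-2,2-di(propan-2-yl)-4,7-dihydro-1,3,2-dioxasilepin-4-yl]prop-2-enoate | COC(=O)C(=C)[C@H]1C=C[C@@H](C=C)O[Si](C(C)C)(C(C)C)O1
F2 | step 4 | methyl (3R,4Z,6R)-3,6-dihydroxy-2-methylideneocta-4,7-dienoate | COC(=O)C(=C)[C@H](O)/C=C\[C@H](O)C=C
F3 | step 4 | methyl (3S,6R)-3,6-dihydroxycyclohexa-1,4-diene-1-carboxylate | COC(=O)C1=C[C@@H](O)C=C[C@H]1O
F4 | step 4 | methyl (3R,4S,5R,6S)-3,4,5,6-tetrahydroxycyclohex-1-ene-1-carboxylate | COC(=O)C1=C[C@@H](O)[C@H](O)[C@H](O)[C@H]1O
F5 | step 8 | 2,3:4,7-di-O-isopropylidene derivative of 12 | CC1(C)OCC2=C[C@@H](O)[C@@H]3OC(C)(C)O[C@@H]3[C@H]2O1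
F6 | step 8 | 1-O-benzoyl-2,3:4,7-di-O-isopropylidene derivative of 12 | CC1(C)OCC2=C[C@@H](OC(=O)c4ccccc4)[C@@H]3OC(C)(C)O[C@@H]3[C@H]2O1
F7 | step 2 | methyl (3R)-3-(acetyloxy)-2-methylidenepent-4-enoate | C=C[C@@H](OC(C)=O)C(=C)C(=O)OC
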